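The cycloheptane ring of the trans-fused hydroazulene (daucane) core is divided into a three-carbon unit (C1 with its angular methyl, C10, C9) and a four-carbon unit (C8 with its methyl, C7, C6, C5). One gold-catalysed intramolecular (4+3) cycloaddition of an acyclic allene–silyloxydiene joins them: it forms the ring-fusion bond C1–C5 and the bond C8–C9 that later carries the epoxide oxygen, closing the cyclopentane and the cycloheptane together. The precursor comes from (S)-terpinen-4-ol by ozonolytic ring opening, which keeps the C4 isopropyl carbinol stereocentre; its methyl ketone becomes the allene and its aldehyde the dienol ether. Alkene transposition, ketone reduction and hydroxyl-directed epoxidation complete the target.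

Key step: step 9

Remark (numbering): bicyclic compounds carry daucane numbering: C1 quaternary ring-fusion carbon with the angular methyl, C2 and C3 cyclopentane CH2, C4 isopropyl-bearing carbinol carbon, C5 ring-fusion CH, C6 carbinol carbon, C7 CH2, C8 methyl-bearing carbon, C9, C10 CH2; β is the face of the angular methyl.
Assumption: the target is taken as drawn, with the 4-hydroxybenzoate on the tertiary oxygen at C4 and a free hydroxyl at C6; (S)-(+)-terpinen-4-ol and (E)-1-bromopropene are taken as commercial, isomerically pure materials.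

Step 1
Reactants: 1 (S)-terpinen-4-ol; 2 4-(benzyloxy)benzoyl chloride
Product: 4 (S)-terpinen-4-yl 4-(benzyloxy)benzoate, via lithium (S)-terpinen-4-olate 3 (not isolated)
Conditions: n-BuLi, THF, −78 → 0 °C; then 2, 0 °C → rt
Reagents that add atoms: none
Why: O-acylation of the preformed lithium alkoxide overcomes the low reactivity of the hindered tertiary alcohol, and the stereocentre is not touched.

Step 2
Reactants: 4 (S)-terpinen-4-yl 4-(benzyloxy)benzoate
Product: 7 (S)-1,1-dimethoxy-6-oxo-3-(propan-2-yl)heptan-3-yl 4-(benzyloxy)benzoate, via secondary ozonide 5 (not isolated), via keto aldehyde 6 (not isolated)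
Conditions: O3, CH2Cl2, −78 °C; PPh3, −78 °C → rt; then MeOH, HC(OMe)3, CeCl3·7H2O (cat.), rt
Reagents that add atoms: ozone O=[O+][O-]; trimethyl orthoformate COC(OC)OC
Why: Criegee ozonolysis cleaves the only alkene and so opens the ring while the carbinol stereocentre is kept, and cerium-catalysed acetalisation takes the aldehyde and not the methyl ketone, so the elimination-prone β-acyloxy aldehyde is never isolated.

Step 3
Reactants: 7 (S)-1,1-dimethoxy-6-oxo-3-(propan-2-yl)heptan-3-yl 4-(benzyloxy)benzoate; 8 ethynylmagnesium bromide (HC≡CMgBr)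
Product: 10 (3S)-6-ethynyl-1,1-dimethoxy-6-(methoxycarbonyloxy)-3-(propan-2-yl)heptan-3-yl 4-(benzyloxy)benzoate, via bromomagnesium alkoxide 9 (not isolated)
Conditions: 8, THF, 0 °C; then ClCO2Me, 0 °C → rt
Reagents that add atoms: methyl chloroformate COC(Cl)=O
Why: Grignard 1,2-addition to the methyl ketone is followed by O-acylation of the alkoxide in the same flask; the new carbinol centre forms as both epimers, which does not matter because it becomes an allene carbon in step 4.

Step 4
Reactants: 10 (3S)-6-ethynyl-1,1-dimethoxy-6-(methoxycarbonyloxy)-3-(propan-2-yl)heptan-3-yl 4-(benzyloxy)benzoate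
Product: 11 (S)-1,1-dimethoxy-6-methyl-3-(propan-2-yl)octa-6,7-dien-3-yl 4-(benzyloxy)benzoate
Conditions: Pd2(dba)3·CHCl3 (cat.), P(n-Bu)3, HCO2NH4, THF, 40 °C
Reagents that add atoms: none
Why: Palladium-catalysed formate hydrogenolysis of a tertiary propargylic carbonate with a terminal alkyne proceeds by SN2′ oxidative addition to an allenylpalladium species, formate decarboxylation and reductive elimination, and should deliver the 1,1-disubstituted allene.

Step 5
Reactants: 11 (S)-1,1-dimethoxy-6-methyl-3-(propan-2-yl)octa-6,7-dien-3-yl 4-(benzyloxy)benzoate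
Product: 12 (S)-6-methyl-1-oxo-3-(propan-2-yl)octa-6,7-dien-3-yl 4-(benzyloxy)benzoate
Conditions: LiBF4, MeCN/H2O, rt
Reagents that add atoms: water O
Why: Mild Lewis-acid hydrolysis of the dimethyl acetal releases the aldehyde without base, so the allene, the tertiary ester and the β-acyloxy aldehyde itself should survive.

Step 6
Reactants: 12 (S)-6-methyl-1-oxo-3-(propan-2-yl)octa-6,7-dien-3-yl 4-(benzyloxy)benzoate; 13 (E)-1-bromopropene
Product: 15 (2E,6S)-4-hydroxy-9-methyl-6-(propan-2-yl)undeca-2,9,10-trien-6-yl 4-(benzyloxy)benzoate, via (E)-1-propenyllithium 14 (not isolated)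
Conditions: 13, t-BuLi, Et2O, −78 °C; then 12, −78 °C; NH4Cl (aq)
Reagents that add atoms: none
Why: Halogen–lithium exchange keeps the alkene geometry and the alkenyllithium adds to the aldehyde far faster than to the hindered tertiary ester at −78 °C; the carbinol forms as both epimers and is oxidised in step 7.

Step 7
Reactants: 15 (2E,6S)-4-hydroxy-9-methyl-6-(propan-2-yl)undeca-2,9,10-trien-6-yl 4-(benzyloxy)benzoate
Product: 16 (2E,6S)-9-methyl-4-oxo-6-(propan-2-yl)undeca-2,9,10-trien-6-yl 4-(benzyloxy)benzoate
Conditions: Dess–Martin periodinane, NaHCO3, CH2Cl2, 0 °C → rt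
Reagents that add atoms: none
Why: Dess–Martin oxidation of the allylic alcohol gives the (E)-enone under buffered, non-basic conditions that spare the allene and the β-acyloxy ketone.

Step 8
Reactants: 16 (2E,6S)-9-methyl-4-oxo-6-(propan-2-yl)undeca-2,9,10-trien-6-yl 4-(benzyloxy)benzoate
Product: 17 (2E,4Z,6R)-4-(tert-butyldimethylsilyloxy)-9-methyl-6-(propan-2-yl)undeca-2,4,9,10-tetraen-6-yl 4-(benzyloxy)benzoate
Conditions: TBSOTf, Et3N, CH2Cl2, −78 °C
Reagents that add atoms: tert-butyldimethylsilyl triflate CC(C)(C)[Si](C)(C)OS(=O)(=O)C(F)(F)F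
Why: Soft enolisation with silyl triflate and amine removes the α′ proton and should give the cross-conjugated 2-silyloxydiene as the (Z)-enol ether (quaternary substituent cis to the silyloxy group) without a free enolate that could expel the β-acyloxy group.

Step 9
Reactants: 17 (2E,4Z,6R)-4-(tert-butyldimethylsilyloxy)-9-methyl-6-(propan-2-yl)undeca-2,4,9,10-tetraen-6-yl 4-(benzyloxy)benzoate
Product: 18 4β-[4-(benzyloxy)benzoyloxy]-6-(tert-butyldimethylsilyloxy)dauca-6,9-diene
Conditions: [Au(NCMe){P(t-Bu)2(2-biphenylyl)}]SbF6 (cat.), 4 Å molecular sieves, CH2Cl2, −20 °C → rt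
Reagents that add atoms: none
Why: The cationic gold centre binds the allene and turns it into a gold-bound allyl cation whose tertiary terminus (C1) is attacked by the nucleophilic terminus C5 of the silyloxydiene, the other allyl terminus (C9) then bonding to the diene terminus C8; the gold carbene left at C10 undergoes a 1,2-hydride shift from C9, which releases the catalyst and leaves the C9=C10 alkene and the C6=C7 silyl enol ether. The closest known reaction type is the gold- or platinum-catalysed intramolecular (4+3) cycloaddition of allene-tethered 1,3-dienes to hydroazulenes. The cyclopentane closes as a 5-exo attack across the three-atom tether (bond C1–C5), and the cycloheptadiene closes by terminus-to-terminus bonding of the three-carbon and four-carbon units (bond C8–C9). The exo-like transition state typical of this cycloaddition should place the angular methyl at C1 trans to H-5 (trans ring fusion), and allylic 1,3-strain in the (Z)-silyl enol ether holds the C4–O bond in the diene plane so that the tether delivers the allene to the face opposite the isopropyl group, which fixes C1 and C5 relative to C4; the C8 methine centre set here is removed in step 10. The step needs (4+3) closure to win over protodemetalation after the first bond, formal (3+2) closure at the oxocarbenium carbon and a 1,2-alkyl shift of the carbene, which the anhydrous medium and the electron-rich biarylphosphine ligand (known to favour the 1,2-hydride shift) are meant to secure.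

Step 10
Reactants: 18 4β-[4-(benzyloxy)benzoyloxy]-6-(tert-butyldimethylsilyloxy)dauca-6,9-diene
Product: 19 4β-[4-(benzyloxy)benzoyloxy]-6-(tert-butyldimethylsilyloxy)dauca-6,8-diene
Conditions: RuHCl(CO)(PPh3)3 (cat.), toluene, 80 °C
Reagents that add atoms: none
Why: Transition-metal hydride alkene isomerisation: the ruthenium hydride adds to and eliminates from the disubstituted C9=C10 alkene and so moves it to C8=C9, into conjugation with the silyl enol ether, where the trisubstituted 1-silyloxy-1,3-diene is the thermodynamic end point and the C8 stereocentre disappears.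

Step 11
Reactants: 19 4β-[4-(benzyloxy)benzoyloxy]-6-(tert-butyldimethylsilyloxy)dauca-6,8-diene
Product: 20 4β-[4-(benzyloxy)benzoyloxy]dauc-8-en-6-one
Conditions: TBAF, AcOH, THF, −78 → 0 °C
Reagents that add atoms: none
Why: Fluoride cleaves the silyl dienol ether and the buffered medium protonates kinetically at the α-carbon C7 (deconjugative protonation), which should give the β,γ-unsaturated ketone while staying too weakly basic for β-elimination of the C4 ester.

Step 12
Reactants: 20 4β-[4-(benzyloxy)benzoyloxy]dauc-8-en-6-one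
Product: 21 4β-[4-(benzyloxy)benzoyloxy]dauc-8-en-6α-ol
Conditions: (R)-2-methyl-CBS-oxazaborolidine (cat.), catecholborane, toluene, −78 °C; pH 7 buffer
Reagents that add atoms: none
Why: Corey–Bakshi–Shibata reduction: with the ring-fusion methine as the large flank and the C7 methylene as the small one, the (R)-oxazaborolidine should deliver hydride to the β-face and give the 6α-alcohol ((S)-carbinol), and catecholborane at low temperature leaves the alkene and the ester alone.

Step 13
Reactants: 21 4β-[4-(benzyloxy)benzoyloxy]dauc-8-en-6α-ol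
Product: 22 4β-[4-(benzyloxy)benzoyloxy]-8α,9α-epoxydaucan-6α-ol
Conditions: VO(acac)2 (cat.), t-BuOOH, CH2Cl2, 0 °C → rt
Reagents that add atoms: tert-butyl hydroperoxide CC(C)(C)OO
Why: Vanadium-catalysed epoxidation is directed by the homoallylic 6α-hydroxyl, which binds the metal peroxide and delivers oxygen to the α-face of the C8=C9 alkene, the face that is also opposite the angular methyl.

Step 14
Reactants: 22 4β-[4-(benzyloxy)benzoyloxy]-8α,9α-epoxydaucan-6α-ol
Product: 23 4β-(4-hydroxybenzoyloxy)-8α,9α-epoxydaucan-6α-ol (target)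
Conditions: H2, Pd/C, EtOAc, rt
Reagents that add atoms: none
Why: Hydrogenolysis of the benzyl aryl ether under neutral conditions frees the phenol; the trialkyl epoxide and the tertiary ester are not expected to react, and the absence of base avoids acyl migration to the C6 hydroxyl.

Compound list
1 | (S)-(+)-terpinen-4-ol | CC(C)[C@@]1(O)CC=C(C)CC1 | starting material
2 | 4-(benzyloxy)benzoyl chloride | O=C(Cl)c1ccc(OCc2ccccc2)cc1 | starting material
3 | lithium (S)-terpinen-4-olate | CC(C)[C@@]1(O[Li])CC=C(C)CC1 | intermediate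
4 | (S)-terpinen-4-yl 4-(benzyloxy)benzoate | CC(C)[C@@]1(OC(=O)c2ccc(OCc3ccccc3)cc2)CC=C(C)CC1 | intermediate
5 | secondary ozonide (1,2,4-trioxolane) of 4; carbinol configuration unchanged | CC(C)[C@@]1(OC(=O)c2ccc(OCc3ccccc3)cc2)CC2OOC(C)(CC1)O2 | intermediate
6 | (S)-1,6-dioxo-3-(propan-2-yl)heptan-3-yl 4-(benzyloxy)benzoate (keto aldehyde) | CC(C)[C@@](OC(=O)c1ccc(OCc2ccccc2)cc1)(CC=O)CCC(C)=O | intermediate
7 | (S)-1,1-dimethoxy-6-oxo-3-(propan-2-yl)heptan-3-yl 4-(benzyloxy)benzoate | CC(C)[C@@](OC(=O)c1ccc(OCc2ccccc2)cc1)(CC(OC)OC)CCC(C)=O | intermediate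
8 | ethynylmagnesium bromide | C#C[Mg]Br | starting material
9 | bromomagnesium alkoxide of the tertiary propargylic alcohol (both epimers at C6) | CC(C)[C@@](OC(=O)c1ccc(OCc2ccccc2)cc1)(CC(OC)OC)CCC(C)(C#C)O[Mg]Br | intermediate
10 | (3S)-6-ethynyl-1,1-dimethoxy-6-(methoxycarbonyloxy)-3-(propan-2-yl)heptan-3-yl 4-(benzyloxy)benzoate (both epimers at C6) | CC(C)[C@@](OC(=O)c1ccc(OCc2ccccc2)cc1)(CC(OC)OC)CCC(C)(C#C)OC(=O)OC | intermediate
11 | (S)-1,1-dimethoxy-6-methyl-3-(propan-2-yl)octa-6,7-dien-3-yl 4-(benzyloxy)benzoate | CC(C)[C@@](OC(=O)c1ccc(OCc2ccccc2)cc1)(CC(OC)OC)CCC(C)=C=C | intermediate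
12 | (S)-6-methyl-1-oxo-3-(propan-2-yl)octa-6,7-dien-3-yl 4-(benzyloxy)benzoate | CC(C)[C@@](OC(=O)c1ccc(OCc2ccccc2)cc1)(CC=O)CCC(C)=C=C | intermediate
13 | (E)-1-bromopropene | C/C=C/Br | starting material
14 | (E)-1-propenyllithium | C/C=C/[Li] | intermediate
15 | (2E,6S)-4-hydroxy-9-methyl-6-(propan-2-yl)undeca-2,9,10-trien-6-yl 4-(benzyloxy)benzoate (both epimers at C4) | CC(C)[C@@](OC(=O)c1ccc(OCc2ccccc2)cc1)(CC(O)/C=C/C)CCC(C)=C=C | intermediate
16 | (2E,6S)-9-methyl-4-oxo-6-(propan-2-yl)undeca-2,9,10-trien-6-yl 4-(benzyloxy)benzoate | CC(C)[C@@](OC(=O)c1ccc(OCc2ccccc2)cc1)(CC(=O)/C=C/C)CCC(C)=C=C | intermediate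
17 | (2E,4Z,6R)-4-(tert-butyldimethylsilyloxy)-9-methyl-6-(propan-2-yl)undeca-2,4,9,10-tetraen-6-yl 4-(benzyloxy)benzoate | CC(C)[C@@](OC(=O)c1ccc(OCc2ccccc2)cc1)(/C=C(O[Si](C)(C)C(C)(C)C)/C=C/C)CCC(C)=C=C | intermediate
18 | 4β-[4-(benzyloxy)benzoyloxy]-6-(tert-butyldimethylsilyloxy)dauca-6,9-diene; trans-fused, 1β-methyl, 5α-H, 8β-methyl | CC(C)[C@]1(OC(=O)c2ccc(OCc3ccccc3)cc2)CC[C@]2(C)C=C[C@@H](C)C=C(O[Si](C)(C)C(C)(C)C)[C@H]21 | intermediate
19 | 4β-[4-(benzyloxy)benzoyloxy]-6-(tert-butyldimethylsilyloxy)dauca-6,8-diene; trans-fused, 1β-methyl, 5α-H | CC(C)[C@]1(OC(=O)c2ccc(OCc3ccccc3)cc2)CC[C@]2(C)CC=C(C)C=C(O[Si](C)(C)C(C)(C)C)[C@H]21 | intermediate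
20 | 4β-[4-(benzyloxy)benzoyloxy]dauc-8-en-6-one | CC(C)[C@]1(OC(=O)c2ccc(OCc3ccccc3)cc2)CC[C@]2(C)CC=C(C)CC(=O)[C@H]21 | intermediate
21 | 4β-[4-(benzyloxy)benzoyloxy]dauc-8-en-6α-ol | CC(C)[C@]1(OC(=O)c2ccc(OCc3ccccc3)cc2)CC[C@]2(C)CC=C(C)C[C@H](O)[C@H]21 | intermediate
22 | 4β-[4-(benzyloxy)benzoyloxy]-8α,9α-epoxydaucan-6α-ol | CC(C)[C@]1(OC(=O)c2ccc(OCc3ccccc3)cc2)CC[C@]2(C)C[C@@H]3O[C@]3(C)C[C@H](O)[C@H]21 | intermediate
23 | 4β-(4-hydroxybenzoyloxy)-8α,9α-epoxydaucan-6α-ol; trans-fused, 1β-methyl, 5α-H | CC(C)[C@]1(OC(=O)c2ccc(O)cc2)CC[C@]2(C)C[C@@H]3O[C@]3(C)C[C@H](O)[C@H]21 | target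

Total step count: 14 steps.
Longest linear sequence: 14 steps (from 1).

Steps most likely to fail

Step 9 (key cycloaddition). The capture of the gold-bound allyl cation may stop after the first C–C bond (protodemetalation or loss of the silyl group), close in a formal (3+2) sense, or give the cis-fused isomer. The fallback sets out from 17 and comes back at 18, and it makes the two ring bonds in separate operations. Compound 17 is treated with the same gold catalyst in CH2Cl2 containing MeOH, so that only the 5-exo carbocyclisation of the silyl enol ether onto the allene takes place and the vinylgold intermediate is protonated; this should give the trans-vinylcyclopentyl (E)-propenyl ketone F1. Conjugate addition of (CH2=CH)2CuLi with TMSCl in THF at −78 °C to the enone gives the dienyl ketone F2; its enolate lies on the C7 side, so the C4 ester is not at risk. Ring-closing metathesis with second-generation Grubbs catalyst in CH2Cl2 closes the cycloheptene to the dauc-9-en-6-one F3. Silylation with TBSOTf and Et3N on the less hindered methylene side then gives 18 together with its epimer at C8, and both converge in step 10.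

Step 10 (alkene transposition). The ruthenium hydride may fail to engage the hindered alkene next to the quaternary carbon, or may move the silyl enol ether instead. The fallback sets out from 18 and comes back at 19 by an oxidation–reduction detour. Saegusa–Ito oxidation of 18 with Pd(OAc)2 in MeCN gives the linear dienone F4. Hydrogenation with RhCl(PPh3)3 and H2 in benzene saturates the disubstituted C9=C10 alkene and leaves the trisubstituted enone and the benzyl ether, giving the enone F5. Thermodynamic γ-silylation with TBSOTf and Et3N then gives the extended silyl dienol ether 19; the α′ position is a hindered ring-fusion methine and should not compete.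

Step 12 (ketone reduction). Catalyst control may not overcome the substrate bias for hydride attack from the α-face, so the 6β-epimer may dominate. The fallback sets out from 20 and comes back at 21 by accepting the substrate bias and inverting. Reduction of 20 with LiBH(s-Bu)3 in THF at −78 °C should give the 6β-alcohol F6. Mitsunobu inversion with HCO2H, PPh3 and DIAD gives the 6α-formate F7. Brief methanolysis with KHCO3 in MeOH, which the hindered tertiary aryl ester should survive, gives 21.

Further compounds
F1 | step 9 | (E)-1-{2-methyl-5-(propan-2-yl)-5-[4-(benzyloxy)benzoyloxy]-2-vinylcyclopentyl}but-2-en-1-one; vinyl and acyl trans, ring stereocentres as C1, C4, C5 of 18 | CC(C)[C@]1(OC(=O)c2ccc(OCc3ccccc3)cc2)CC[C@](C)(C=C)[C@H]1C(=O)/C=C/C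
F2 | step 9 | 1-{2-methyl-5-(propan-2-yl)-5-[4-(benzyloxy)benzoyloxy]-2-vinylcyclopentyl}-3-methylpent-4-en-1-one; both epimers at the new methyl-bearing carbon | CC(C)[C@]1(OC(=O)c2ccc(OCc3ccccc3)cc2)CC[C@](C)(C=C)[C@H]1C(=O)CC(C)C=C
F3 | step 9 | 4β-[4-(benzyloxy)benzoyloxy]dauc-9-en-6-one; both epimers at C8 | CC(C)[C@]1(OC(=O)c2ccc(OCc3ccccc3)cc2)CC[C@]2(C)C=CC(C)CC(=O)[C@H]21
F4 | step 10 | 4β-[4-(benzyloxy)benzoyloxy]dauca-7,9-dien-6-one | CC(C)[C@]1(OC(=O)c2ccc(OCc3ccccc3)cc2)CC[C@]2(C)C=CC(C)=CC(=O)[C@H]21
F5 | step 10 | 4β-[4-(benzyloxy)benzoyloxy]dauc-7-en-6-one | CC(C)[C@]1(OC(=O)c2ccc(OCc3ccccc3)cc2)CC[C@]2(C)CCC(C)=CC(=O)[C@H]21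
F6 | step 12 | 4β-[4-(benzyloxy)benzoyloxy]dauc-8-en-6β-ol | CC(C)[C@]1(OC(=O)c2ccc(OCc3ccccc3)cc2)CC[C@]2(C)CC=C(C)C[C@@H](O)[C@H]21
F7 | step 12 | 4β-[4-(benzyloxy)benzoyloxy]dauc-8-en-6α-yl formate | CC(C)[C@]1(OC(=O)c2ccc(OCc3ccccc3)cc2)CC[C@]2(C)CC=C(C)C[C@H](OC=O)[C@H]21
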